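**Plan**

- Numbering: ester carbon C1, chain C2–C7, ring C8–C12 (C9 ketone, C10 chlorinated, C12 acetoxylated), octenyl chain C13–C20.
- Retrosynthesis: remove the C12 acetate, then cut the ring at C10=C11 and C9–C8 together. This gives an open chain with a C11 aldehyde, the C12 carbinol and a C8 alkenylstannane, plus a two-carbon chloro(phosphono)acetyl chloride (C9, C10). Further back: C8–Sn to the C7≡C8 alkyne, C6–C7 (Sonogashira), C7 (alkyne homologation of a C8 aldehyde), the C12 epoxide, and the C11 methylene added to (4Z)-dec-4-enal.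
- Enabling feature: C12 is fully substituted, so the C11 aldehyde has no α-hydrogen and survives while vinylic C8 is acylated. C9 lies between vinylic C8 and C10, whose chlorine and carbonyl stabilise a phosphonate carbanion, so one reagent is the acyl electrophile for C8 and the olefinating carbanion for C11. The five-membered ring C8–C12 fixes the C10=C11 geometry.
- Forward: C11–C20 chain with the C12 epoxide, then the C8 alkyne, then the C1–C6 chain joined at C7, then tin placed on C8 through a silicon tether from the C11 oxygen (helpers: silicon, iodine, tin, phosphonate, all removed on the way). The only ring closes in the key step; acetylation ends the route.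
- Stereochemistry: C12 from Sharpless epoxidation with L-(+)-diethyl tartrate, never part of a bond-forming event afterwards; 14Z bought with the starting aldehyde; 5E from syn hydrozirconation; 7E from syn hydrosilylation, carried through iodine, tin and palladium with retention.

Key step: step 14

Assumption: (4Z)-dec-4-enal, methyl hex-5-ynoate and ethyl 2-chloro-2-(diethoxyphosphoryl)acetate are bought; the tertiary hydroxyl at C12 is carried unprotected until the last step.

**Route**

Step 1
Reactants: 1 (4Z)-dec-4-enal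
Product: 3 (4Z)-2-methylidenedec-4-en-1-ol, via (4Z)-2-methylidenedec-4-enal 2 (not isolated)
Conditions: 37% aq. CH2O, pyrrolidine (10 mol%), propanoic acid (10 mol%), i-PrOH, 45 °C; then MeOH, CeCl3·7H2O, NaBH4, 0 °C
Reagents that add atoms: formaldehyde, C=O
Why: Amine-catalysed Mannich condensation and elimination (α-methylenation of an aldehyde) should give the 2-substituted acrolein, which is reduced at once by Luche 1,2-reduction before it can dimerise; the 4Z alkene is untouched and no stereocentre is formed.

Step 2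
Reactants: 3 (4Z)-2-methylidenedec-4-en-1-ol
Product: 4 [(2S)-2-[(2Z)-oct-2-en-1-yl]oxiran-2-yl]methanol
Conditions: Ti(O-i-Pr)4 (10 mol%), L-(+)-diethyl tartrate (12 mol%), t-BuOOH, 4 Å molecular sieves, CH2Cl2, −20 °C; aqueous tartaric acid work-up
Reagents that add atoms: tert-butyl hydroperoxide, CC(C)(C)OO
Why: Sharpless asymmetric epoxidation: the allylic hydroxyl binds titanium, so only the 1,1-disubstituted allylic alkene is oxidised, and the L-(+)-tartrate should deliver oxygen to the face that gives the (S)-epoxide (the sense that gives (S)-2-methylglycidol from 2-methylprop-2-en-1-ol), which sets C12.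

Step 3
Reactants: 4 [(2S)-2-[(2Z)-oct-2-en-1-yl]oxiran-2-yl]methanol
Product: 5 (2R)-2-[(2Z)-oct-2-en-1-yl]oxirane-2-carbaldehyde
Conditions: SO3·pyridine, DMSO, Et3N, CH2Cl2, 0 °C
Reagents that add atoms: none
Why: Parikh–Doering oxidation of a primary epoxy alcohol is mild and weakly basic, and the aldehyde has no α-hydrogen, so C12 cannot epimerise (the descriptor changes only by priority).

Step 4
Reactants: 5 (2R)-2-[(2Z)-oct-2-en-1-yl]oxirane-2-carbaldehyde
Product: 6 (2S)-2-ethynyl-2-[(2Z)-oct-2-en-1-yl]oxirane
Conditions: dimethyl (1-diazo-2-oxopropyl)phosphonate, K2CO3, MeOH, 0 → 23 °C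
Reagents that add atoms: dimethyl (1-diazo-2-oxopropyl)phosphonate, CC(=O)C(=[N+]=[N-])P(=O)(OC)OC
Why: Ohira–Bestmann (Seyferth–Gilbert) homologation turns the non-enolisable aldehyde into the terminal alkyne (C8≡C7) through an alkylidene carbene 1,2-shift, without touching the epoxide stereocentre.

Step 5
Reactants: 6 (2S)-2-ethynyl-2-[(2Z)-oct-2-en-1-yl]oxirane
Product: 7 (2S,4Z)-2-ethynyldec-4-ene-1,2-diol
Conditions: KOH, DMSO–H2O (4:1), 70 °C
Reagents that add atoms: water, O
Why: Base-mediated SN2 opening by hydroxide at the unsubstituted epoxide carbon (C11) leaves the C12–O bond intact, so the tertiary carbinol keeps its configuration, whereas acid would ionise the propargylic carbon.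

Step 6
Reactants: 8 methyl hex-5-ynoate
Product: 10 methyl (5E)-6-iodohex-5-enoate, via alkenylzirconocene chloride 9 (not isolated)
Conditions: Cp2Zr(H)Cl, THF, 23 °C; then N-iodosuccinimide, 0 °C
Reagents that add atoms: N-iodosuccinimide, O=C1CCC(=O)N1I
Why: Hydrozirconation of a terminal alkyne is syn and places zirconium on the terminal carbon, and iodinolysis proceeds with retention, which should give the (E)-iodoalkene; the ester tolerates the short exposure.

Step 7
Reactants: 7 (2S,4Z)-2-ethynyldec-4-ene-1,2-diol; 10 methyl (5E)-6-iodohex-5-enoate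
Product: 11 methyl (5E,9S,11Z)-9-hydroxy-9-(hydroxymethyl)heptadeca-5,11-dien-7-ynoate
Conditions: PdCl2(PPh3)2 (cat.), CuI (cat.), Et3N, THF, 23 °C
Reagents that add atoms: none
Why: Sonogashira coupling of a terminal alkyne with an alkenyl iodide forms C6–C7 with retention of the 5E geometry and tolerates the free diol and the ester.

Step 8
Reactants: 11 methyl (5E,9S,11Z)-9-hydroxy-9-(hydroxymethyl)heptadeca-5,11-dien-7-ynoate
Product: 13 methyl (5E,7E)-7-[(4R)-4-hydroxy-2,2-dimethyl-4-[(2Z)-oct-2-en-1-yl]-1,2-oxasilolan-3-ylidene]hept-5-enoate, via dimethylsilyl ether 12 (not isolated)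
Conditions: (HMe2Si)2NH (0.6 equiv), THF, 23 °C; then Pt2[(CH2=CHSiMe2)2O]3 (0.3 mol%), THF, 23 °C
Reagents that add atoms: 1,1,3,3-tetramethyldisilazane, C[SiH](C)N[SiH](C)C
Why: Silylation of the primary hydroxyl followed by platinum-catalysed intramolecular syn hydrosilylation of the homopropargylic silyl ether in the 5-exo-dig mode should put silicon on C8 and hydrogen on C7 on the same side, which fixes both the regiochemistry and the 7E geometry that an untethered hydrometalation would not control.

Step 9
Reactants: 13 methyl (5E,7E)-7-[(4R)-4-hydroxy-2,2-dimethyl-4-[(2Z)-oct-2-en-1-yl]-1,2-oxasilolan-3-ylidene]hept-5-enoate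
Product: 15 methyl (5E,7E,9R,11Z)-9-hydroxy-9-(hydroxymethyl)-8-iodoheptadeca-5,7,11-trienoate, via hexafluoroisopropoxysilyl ether 14 (not isolated)
Conditions: N-iodosuccinimide (1.05 equiv), (CF3)2CHOH, 0 °C; then aq. NaHCO3/Na2S2O3, MeOH
Reagents that add atoms: N-iodosuccinimide, O=C1CCC(=O)N1I
Why: Ipso-iododesilylation of the alkenylsilane through a β-silyl cation in hexafluoropropan-2-ol proceeds with retention of alkene geometry, and the silyl ether left on the C11 oxygen is hydrolysed on work-up.

Step 10
Reactants: 15 methyl (5E,7E,9R,11Z)-9-hydroxy-9-(hydroxymethyl)-8-iodoheptadeca-5,7,11-trienoate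
Product: 16 methyl (5E,7E,9R,11Z)-9-hydroxy-9-(hydroxymethyl)-8-(trimethylstannyl)heptadeca-5,7,11-trienoate
Conditions: Pd(PPh3)4 (cat.), Me3SnSnMe3, THF, 60 °C
Reagents that add atoms: hexamethylditin, C[Sn](C)(C)[Sn](C)(C)C
Why: Palladium-catalysed stannylation of an alkenyl iodide with a distannane (oxidative addition, tin–tin transmetalation, reductive elimination) retains the alkene geometry and is neutral, so the diol and ester survive.

Step 11
Reactants: 16 methyl (5E,7E,9R,11Z)-9-hydroxy-9-(hydroxymethyl)-8-(trimethylstannyl)heptadeca-5,7,11-trienoate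
Product: 17 methyl (5E,7E,9R,11Z)-9-formyl-9-hydroxy-8-(trimethylstannyl)heptadeca-5,7,11-trienoate
Conditions: SO3·pyridine, DMSO, i-Pr2NEt, CH2Cl2, 0 °C
Reagents that add atoms: none
Why: Parikh–Doering oxidation converts only the primary alcohol (the tertiary one cannot be oxidised), is non-acidic so the alkenylstannane is not protodestannylated, and gives an aldehyde without α-hydrogen.

Step 12
Reactants: 18 ethyl 2-chloro-2-(diethoxyphosphoryl)acetate
Product: 19 2-chloro-2-(diethoxyphosphoryl)acetic acid
Conditions: NaOH (1.05 equiv), EtOH–H2O, 0 → 23 °C; then aq. HCl to pH 1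
Reagents that add atoms: sodium hydroxide, [Na+].[OH-]
Why: Saponification cleaves the carboxylic ester much faster than the phosphonate diester, as in the standard preparation of phosphonoacetic acids from their triesters.

Step 13
Reactants: 19 2-chloro-2-(diethoxyphosphoryl)acetic acid
Product: 20 2-chloro-2-(diethoxyphosphoryl)acetyl chloride
Conditions: (COCl)2, DMF (cat.), CH2Cl2, 0 → 23 °C; evaporate and use crude
Reagents that add atoms: oxalyl chloride, ClC(=O)C(Cl)=O
Why: Vilsmeier-type activation with oxalyl chloride gives the acid chloride under base-free conditions, so no ketene is formed from the acidic α-position.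

Step 14
Reactants: 17 methyl (5E,7E,9R,11Z)-9-formyl-9-hydroxy-8-(trimethylstannyl)heptadeca-5,7,11-trienoate; 20 2-chloro-2-(diethoxyphosphoryl)acetyl chloride
Product: 22 methyl (5E,7E)-7-[(2R)-4-chloro-2-hydroxy-2-[(2Z)-oct-2-en-1-yl]-5-oxocyclopent-3-en-1-ylidene]hept-5-enoate, via β-ketophosphonate 21 (not isolated)
Conditions: Pd2(dba)3 (cat.), P(2-furyl)3, THF, 40 °C; then LiCl, i-Pr2NEt, MeCN, 23 °C (same flask)
Reagents that add atoms: none
Why: Zerovalent palladium inserts into the acyl C–Cl bond of 20, the alkenyl group of 17 moves from tin to palladium and reductive elimination forms C9–C8 (Stille acylation of an alkenylstannane by an acid chloride); LiCl and the amine then deprotonate C10 of 21, the carbanion adds to the C11 aldehyde and the oxaphosphetane collapses to C10=C11 (intramolecular Horner–Wadsworth–Emmons olefination of an α-chloro β-ketophosphonate). The cyclopentenone ring C8–C12 closes in the second stage by 5-exo-trig attack of C10 on the aldehyde carbon. No stereocentre is created: C12 is untouched, the C10=C11 geometry is dictated by the five-membered ring, and the 7E geometry is carried over from the stannane because transmetalation and reductive elimination retain configuration. The step needs acylation at C8 and not at the tertiary hydroxyl, which the base-free coupling and the hindered carbinol should secure, and olefination in place of enolisation or aldol chemistry, which the fully substituted C12 secures. Chlorine stays on C10 because the phosphonate, not the halide, leaves in the olefination.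

Step 15
Reactants: 22 methyl (5E,7E)-7-[(2R)-4-chloro-2-hydroxy-2-[(2Z)-oct-2-en-1-yl]-5-oxocyclopent-3-en-1-ylidene]hept-5-enoate
Product: 23 methyl (5E,7E)-7-[(2R)-2-acetoxy-4-chloro-2-[(2Z)-oct-2-en-1-yl]-5-oxocyclopent-3-en-1-ylidene]hept-5-enoate
Conditions: Ac2O, DMAP (cat.), Et3N, CH2Cl2, 0 → 23 °C
Reagents that add atoms: acetic anhydride, CC(=O)OC(C)=O
Why: DMAP-catalysed acylation of the tertiary allylic alcohol acts on oxygen only, so C12 keeps its (R) configuration and the dienone, which has no enolisable position, should survive the mild base.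

**Compound list**

1 | (4Z)-dec-4-enal | CCCCC/C=C\CCC=O | starting material
2 | (4Z)-2-methylidenedec-4-enal | CCCCC/C=C\CC(=C)C=O | intermediate
3 | (4Z)-2-methylidenedec-4-en-1-ol | CCCCC/C=C\CC(=C)CO | intermediate
4 | [(2S)-2-[(2Z)-oct-2-en-1-yl]oxiran-2-yl]methanol | OC[C@@]1(C/C=C\CCCCC)CO1 | intermediate
5 | (2R)-2-[(2Z)-oct-2-en-1-yl]oxirane-2-carbaldehyde | O=C[C@@]1(C/C=C\CCCCC)CO1 | intermediate
6 | (2S)-2-ethynyl-2-[(2Z)-oct-2-en-1-yl]oxirane | C#C[C@@]1(C/C=C\CCCCC)CO1 | intermediate
7 | (2S,4Z)-2-ethynyldec-4-ene-1,2-diol | C#C[C@@](O)(C/C=C\CCCCC)CO | intermediate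
8 | methyl hex-5-ynoate | COC(=O)CCCC#C | starting material
9 | chlorobis(cyclopentadienyl)[(1E)-6-methoxy-6-oxohex-1-en-1-yl]zirconium | COC(=O)CCC/C=C/[Zr](Cl)(C1C=CC=C1)C1C=CC=C1 | intermediate
10 | methyl (5E)-6-iodohex-5-enoate | COC(=O)CCC/C=C/I | intermediate
11 | methyl (5E,9S,11Z)-9-hydroxy-9-(hydroxymethyl)heptadeca-5,11-dien-7-ynoate | COC(=O)CCC/C=C/C#C[C@@](O)(C/C=C\CCCCC)CO | intermediate
12 | methyl (5E,9S,11Z)-9-{[(dimethylsilyl)oxy]methyl}-9-hydroxyheptadeca-5,11-dien-7-ynoate | COC(=O)CCC/C=C/C#C[C@@](O)(C/C=C\CCCCC)CO[SiH](C)C | intermediate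
13 | methyl (5E,7E)-7-[(4R)-4-hydroxy-2,2-dimethyl-4-[(2Z)-oct-2-en-1-yl]-1,2-oxasilolan-3-ylidene]hept-5-enoate | COC(=O)CCC/C=C/C=C1/[Si](C)(C)OC[C@]1(O)C/C=C\CCCCC | intermediate
14 | methyl (5E,7E,9R,11Z)-9-[({[(1,1,1,3,3,3-hexafluoropropan-2-yl)oxy](dimethyl)silyl}oxy)methyl]-9-hydroxy-8-iodoheptadeca-5,7,11-trienoate | COC(=O)CCC/C=C/C=C(/I)[C@](O)(CO[Si](C)(C)OC(C(F)(F)F)C(F)(F)F)C/C=C\CCCCC | intermediate
15 | methyl (5E,7E,9R,11Z)-9-hydroxy-9-(hydroxymethyl)-8-iodoheptadeca-5,7,11-trienoate | COC(=O)CCC/C=C/C=C(/I)[C@](O)(CO)C/C=C\CCCCC | intermediate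
16 | methyl (5E,7E,9R,11Z)-9-hydroxy-9-(hydroxymethyl)-8-(trimethylstannyl)heptadeca-5,7,11-trienoate | COC(=O)CCC/C=C/C=C(/[Sn](C)(C)C)[C@](O)(CO)C/C=C\CCCCC | intermediate
17 | methyl (5E,7E,9R,11Z)-9-formyl-9-hydroxy-8-(trimethylstannyl)heptadeca-5,7,11-trienoate | COC(=O)CCC/C=C/C=C(/[Sn](C)(C)C)[C@](O)(C=O)C/C=C\CCCCC | intermediate
18 | ethyl 2-chloro-2-(diethoxyphosphoryl)acetate | CCOC(=O)C(Cl)P(=O)(OCC)OCC | starting material
19 | 2-chloro-2-(diethoxyphosphoryl)acetic acid | OC(=O)C(Cl)P(=O)(OCC)OCC | intermediate
20 | 2-chloro-2-(diethoxyphosphoryl)acetyl chloride | ClC(=O)C(Cl)P(=O)(OCC)OCC | intermediate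
21 | methyl (5E,7E,9S,11Z)-8-[2-chloro-2-(diethoxyphosphoryl)acetyl]-9-formyl-9-hydroxyheptadeca-5,7,11-trienoate (both epimers at the chlorinated carbon) | COC(=O)CCC/C=C/C=C(/C(=O)C(Cl)P(=O)(OCC)OCC)[C@](O)(C=O)C/C=C\CCCCC | intermediate
22 | methyl (5E,7E)-7-[(2R)-4-chloro-2-hydroxy-2-[(2Z)-oct-2-en-1-yl]-5-oxocyclopent-3-en-1-ylidene]hept-5-enoate | COC(=O)CCC/C=C/C=C1/C(=O)C(Cl)=C[C@]1(O)C/C=C\CCCCC | intermediate
23 | methyl (5E,7E)-7-[(2R)-2-acetoxy-4-chloro-2-[(2Z)-oct-2-en-1-yl]-5-oxocyclopent-3-en-1-ylidene]hept-5-enoate | COC(=O)CCC/C=C/C=C1/C(=O)C(Cl)=C[C@]1(OC(C)=O)C/C=C\CCCCC | target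

**Count and risks**

Total step count: 15. Longest linear sequence: 12 (steps 1–5, 7–11, 14, 15).

Steps most likely to fail:

Step 14. Transmetalation at the hindered, α-branched alkenyltin may be slow, so that protodestannylation or loss of carbon monoxide or chloride from the acylpalladium competes. In the basic stage the hydroxy aldehyde may undergo an α-ketol shift before it is olefinated. The fallback sets out from 17 and replaces the phosphonate olefination by a chromium-mediated reductive olefination. Stille acylation of 17 with trichloroacetyl chloride (Pd2(dba)3, P(2-furyl)3, THF) should give the trichloromethyl ketone methyl (5E,7E,9S,11Z)-9-formyl-9-hydroxy-8-(trichloroacetyl)heptadeca-5,7,11-trienoate F1. CrCl2 in THF then reduces the trichloromethyl group to a chromium enolate, which adds to the C11 aldehyde; a second reduction expels the chromium alkoxide and leaves the chloro-olefin. This is the known chromium-mediated condensation of aldehydes with trichloromethyl carbonyl compounds, and it comes back to the route at 22.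

Step 9. The iodonium ion may be captured by the free tertiary hydroxyl (iodoetherification onto the 11Z alkene) or may add to the diene, and ipso substitution may lose part of the alkene geometry. The fallback sets out from 11 and avoids both the silicon tether and the electrophilic attack on the π system. The diol is converted to its dilithium dialkoxide with LiN(SiMe3)2 at −78 °C, and alkoxide-directed syn hydrozirconation with Cp2Zr(H)Cl places zirconium on C8. This gives the dilithium salt of methyl (5E,7E,9R,11Z)-8-[chlorobis(cyclopentadienyl)zirconio]-9-oxido-9-(oxidomethyl)heptadeca-5,7,11-trienoate F2. Iodinolysis of its carbon–zirconium bond with N-iodosuccinimide at −78 °C and work-up with aqueous NH4Cl comes back to the route at 15.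

Step 5. Hydroxide opening of the 2,2-disubstituted epoxide may be slow at a temperature at which the alkynyl epoxide starts to isomerise or to open at the propargylic carbon with loss of configuration. The fallback sets out from 6 and uses an anhydrous alkoxide in place of water. Sodium 4-methoxybenzyl oxide (from the alcohol and NaH) in DMF opens the epoxide at the unsubstituted carbon to give (2S,4Z)-2-ethynyl-1-[(4-methoxyphenyl)methoxy]dec-4-en-2-ol F3. Sonogashira coupling with 10 gives methyl (5E,9S,11Z)-9-hydroxy-9-{[(4-methoxyphenyl)methoxy]methyl}heptadeca-5,11-dien-7-ynoate F4. Oxidative removal of the benzyl ether with DDQ in wet CH2Cl2 comes back to the route at 11.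

Further compounds
F1 | step 14 | methyl (5E,7E,9S,11Z)-9-formyl-9-hydroxy-8-(trichloroacetyl)heptadeca-5,7,11-trienoate | COC(=O)CCC/C=C/C=C(/C(=O)C(Cl)(Cl)Cl)[C@](O)(C=O)C/C=C\CCCCC
F2 | step 9 | dilithium salt of methyl (5E,7E,9R,11Z)-8-[chlorobis(cyclopentadienyl)zirconio]-9-oxido-9-(oxidomethyl)heptadeca-5,7,11-trienoate | COC(=O)CCC/C=C/C=C(/[Zr](Cl)(C1C=CC=C1)C1C=CC=C1)[C@]([O-])(C[O-])C/C=C\CCCCC.[Li+].[Li+]
F3 | step 5 | (2S,4Z)-2-ethynyl-1-[(4-methoxyphenyl)methoxy]dec-4-en-2-ol | C#C[C@@](O)(C/C=C\CCCCC)COCc1ccc(OC)cc1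
F4 | step 5 | methyl (5E,9S,11Z)-9-hydroxy-9-{[(4-methoxyphenyl)methoxy]methyl}heptadeca-5,11-dien-7-ynoate | COC(=O)CCC/C=C/C#C[C@@](O)(C/C=C\CCCCC)COCc1ccc(OC)cc1
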